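**Plan**
- Retrosynthetic cuts, in order: the two O–CH3 bonds that mask the C5 and C7 phenols; O1–C8a of the pyranone (oxidative aryl C–H / enol O–H coupling); C2–C3 (Claisen condensation of a methyl ketone with a palmitate ester); C4–C4a (Friedel–Crafts acylation); the C6–CH3 bond (formylation, then reduction), leading back to 2-methylresorcinol.
- Forward: the fully substituted arene is built first, the C16 chain is joined to the acetyl group, the pyranone (the only ring formed) closes in the penultimate step, and demethylation finishes the route.
- Enabling feature: O1–C8a is the aryl–oxygen bond ortho to the C4 carbonyl. In the open-chain aryl 1,3-diketone, C8a is the only benzene carbon still bearing hydrogen (C5 OMe, C6 Me, C7 OMe, C8 Me), it sits next to the directing ketone, and the enol oxygen on C2 can reach it.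
- Stereochemistry: the target has no stereocentre, so nothing has to be set or preserved.

Key step: step 6

Remark: the target contains no stereogenic element, so the "single enantiomer" is the one achiral compound and no step needs stereocontrol.
Remark: catalyst-bound palladium species and Lewis acid adducts are treated as mechanistic states of a step, not as numbered compounds; diketone 11 is drawn in the diketo form although it should be largely enolised.

Step 1
Reactants: 1 2-methylresorcinol (2-methylbenzene-1,3-diol)
Product: 3 2,4-dihydroxy-3-methylbenzaldehyde, via aryl iminium chloride 2 (not isolated)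
Conditions: POCl3, DMF, MeCN, −15 → 25 °C; then H2O, 50 °C
Reagents that add atoms: N,N-dimethylformamide, CN(C)C=O (formyl carbon); water, O (carbonyl oxygen)
Why: Vilsmeier–Haack formylation, in which the chloroiminium ion should attack C4 (ortho to one hydroxyl and para to the other, equivalent to C6, with C2 blocked by methyl) and the iminium salt is hydrolysed to the aldehyde on warming with water.

Step 2
Reactants: 3 2,4-dihydroxy-3-methylbenzaldehyde
Product: 5 2,4-dimethylbenzene-1,3-diol, via benzylic alcohol 4 (not isolated)
Conditions: H2 (3 bar), 10% Pd/C, AcOH, cat. HCl, 25 °C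
Reagents that add atoms: none
Why: Catalytic hydrogenolysis of an ortho/para-hydroxybenzaldehyde, in which the aldehyde is hydrogenated to an electron-rich benzylic alcohol whose C–O bond should be cleaved readily on Pd/C in acid to leave the methyl group.

Step 3
Reactants: 5 2,4-dimethylbenzene-1,3-diol
Product: 6 1,3-dimethoxy-2,4-dimethylbenzene
Conditions: MeI (3 equiv), K2CO3, DMF, 40 °C
Reagents that add atoms: iodomethane, CI
Why: Williamson O-methylation of both phenoxides in a polar aprotic solvent, with excess iodomethane expected to carry the more hindered hydroxyl between the two methyl groups to completion.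

Step 4
Reactants: 6 1,3-dimethoxy-2,4-dimethylbenzene; 7 acetyl chloride
Product: 8 1-(2,4-dimethoxy-3,5-dimethylphenyl)ethan-1-one
Conditions: AlCl3 (1.1 equiv), CH2Cl2, −10 → 0 °C; then ice/1 M HCl
Reagents that add atoms: none
Why: Friedel–Crafts acylation, in which the acylium ion should enter C6, the only free position ortho to one methoxy group and para to the other, while low temperature and a single equivalent of Lewis acid guard the ether next to the new ketone.

Step 5
Reactants: 8 1-(2,4-dimethoxy-3,5-dimethylphenyl)ethan-1-one; 9 methyl palmitate (methyl hexadecanoate)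
Product: 11 1-(2,4-dimethoxy-3,5-dimethylphenyl)octadecane-1,3-dione, via sodium diketonate 10 (not isolated)
Conditions: NaH (2.5 equiv), THF, 0 °C → reflux; then 1 M HCl
Reagents that add atoms: none
Why: Crossed Claisen condensation, in which the methyl ketone enolate is acylated on carbon by the ester and irreversible deprotonation of the 1,3-diketone to its sodium enolate should pull the equilibrium forward until the acid quench.

Step 6
Reactants: 11 1-(2,4-dimethoxy-3,5-dimethylphenyl)octadecane-1,3-dione
Product: 12 5,7-dimethoxy-6,8-dimethyl-2-pentadecyl-4H-chromen-4-one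
Conditions: Pd(OCOCF3)2 (10 mol%), K2S2O8 (2 equiv), CF3CO2H, 50 °C
Reagents that add atoms: none
Why: Proposed new method: in trifluoroacetic acid, which should keep the diketone protonated and so disfavour an inert O,O-chelate with palladium, the C4 ketone oxygen guides electrophilic Pd(II) to C8a by concerted metalation–deprotonation, giving a five-membered palladacycle that persulfate oxidises to a high-valent aryl–palladium species. Rotation about C4–C4a then lets the Z-enol oxygen on C2 replace the carbonyl ligand, and C(aryl)–O reductive elimination from the resulting seven-membered oxapalladacycle forms O1–C8a and returns Pd(II). The closest known reaction types are Pd(II)-catalysed ketone-directed ortho C–H oxygenation of aryl ketones with persulfate or iodine(III) oxidants in acidic media, and Pd-catalysed O–H/C–H cyclisations of 2-arylphenols and 2-arylbenzoic acids to dibenzofurans and benzochromenones. The pyranone closes as a six-membered ring through oxygen by this ring-contracting reductive elimination, whereas coupling at the central diketone carbon would require a benzocyclobutenone and is excluded by strain; no stereocentre is formed. Site selectivity is fixed by the substrate, since the other ortho position carries methoxy and every remaining ring carbon is substituted. Chemoselectivity over benzylic or arene oxidation rests on chelation-directed palladation, on the acyl-deactivated ring, and on using persulfate in place of an iodine(III) oxidant that would attack the active methylene.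

Step 7
Reactants: 12 5,7-dimethoxy-6,8-dimethyl-2-pentadecyl-4H-chromen-4-one
Product: 14 5,7-dihydroxy-6,8-dimethyl-2-pentadecyl-4H-chromen-4-one, via bis(dibromoboryl) ether 13 (not isolated)
Conditions: BBr3 (5 equiv), CH2Cl2, −78 → 25 °C; then H2O
Reagents that add atoms: none
Why: Lewis-acid ether cleavage with BBr3, in which bromide attack on the O-coordinated methyl groups should release both ethers (C5 assisted by chelation to the C4 carbonyl, C7 by its twisted, more basic oxygen) and the aryl borates hydrolyse on work-up while chromone and alkyl chain stay untouched.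

**Compound list**
1 | 2-methylresorcinol (2-methylbenzene-1,3-diol) | Cc1c(O)cccc1O | starting material
2 | N-[(2,4-dihydroxy-3-methylphenyl)methylidene]-N-methylmethanaminium chloride | C[N+](C)=Cc1ccc(O)c(C)c1O.[Cl-] | intermediate (not isolated)
3 | 2,4-dihydroxy-3-methylbenzaldehyde | O=Cc1ccc(O)c(C)c1O | intermediate
4 | 4-(hydroxymethyl)-2-methylbenzene-1,3-diol | OCc1ccc(O)c(C)c1O | intermediate (not isolated)
5 | 2,4-dimethylbenzene-1,3-diol | Cc1ccc(O)c(C)c1O | intermediate
6 | 1,3-dimethoxy-2,4-dimethylbenzene | COc1ccc(C)c(OC)c1C | intermediate
7 | acetyl chloride | CC(Cl)=O | starting material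
8 | 1-(2,4-dimethoxy-3,5-dimethylphenyl)ethan-1-one | CC(=O)c1cc(C)c(OC)c(C)c1OC | intermediate
9 | methyl palmitate (methyl hexadecanoate) | CCCCCCCCCCCCCCCC(=O)OC | starting material
10 | sodium (Z)-1-(2,4-dimethoxy-3,5-dimethylphenyl)-3-oxooctadec-1-en-1-olate | CCCCCCCCCCCCCCCC(=O)\C=C(/[O-])c1cc(C)c(OC)c(C)c1OC.[Na+] | intermediate (not isolated)
11 | 1-(2,4-dimethoxy-3,5-dimethylphenyl)octadecane-1,3-dione | CCCCCCCCCCCCCCCC(=O)CC(=O)c1cc(C)c(OC)c(C)c1OC | intermediate (key-step precursor)
12 | 5,7-dimethoxy-6,8-dimethyl-2-pentadecyl-4H-chromen-4-one | CCCCCCCCCCCCCCCc1cc(=O)c2c(OC)c(C)c(OC)c(C)c2o1 | intermediate (key-step product)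
13 | 5,7-bis(dibromoboryloxy)-6,8-dimethyl-2-pentadecyl-4H-chromen-4-one | CCCCCCCCCCCCCCCc1cc(=O)c2c(OB(Br)Br)c(C)c(OB(Br)Br)c(C)c2o1 | intermediate (not isolated)
14 | 5,7-dihydroxy-6,8-dimethyl-2-pentadecyl-4H-chromen-4-one | CCCCCCCCCCCCCCCc1cc(=O)c2c(O)c(C)c(O)c(C)c2o1 | target

**Step count and risks**
Total steps: 7. Longest linear sequence: 7 steps (1 to 14); 7 and 9 are commercial and enter directly.

Steps most likely to fail:

1. Step 6 (proposed new method). The catalyst may be sequestered by O,O-chelation of the enolised diketone. The oxidant may attack the enol or the electron-rich ring before palladation occurs. C–O reductive elimination with the enol oxygen may be slower than protodepalladation or capture by trifluoroacetate. Fallback with known chemistry, setting out from 8 and returning at 12: Pd(II)-catalysed ketone-directed ortho C–H oxygenation of the simple aryl methyl ketone (Pd(OCOCF3)2, PhI(OCOCF3)2, DCE, 80 °C) should give 2-acetyl-3,5-dimethoxy-4,6-dimethylphenyl 2,2,2-trifluoroacetate F1. This is hydrolysed on NaHCO3/MeOH work-up to 1-(2-hydroxy-4,6-dimethoxy-3,5-dimethylphenyl)ethan-1-one F2. The lithium dianion of F2 (LiHMDS, THF, −78 °C) is acylated on carbon with palmitoyl chloride to give 1-(2-hydroxy-4,6-dimethoxy-3,5-dimethylphenyl)octadecane-1,3-dione F3. Acid-catalysed cyclodehydration (cat. H2SO4, AcOH, 80 °C) then closes the pyranone to 12. In this variant the C8a oxygen is installed before the chain is attached and the ring closes by classical condensation.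

2. Step 5. Self-condensation of the enolisable ester and incomplete acylation of the ketone enolate may erode conversion. Fallback, setting out from 8 and returning at 11: the lithium enolate of 8 (LDA, THF, −78 °C) is added to hexadecanal in an aldol reaction to give racemic 1-(2,4-dimethoxy-3,5-dimethylphenyl)-3-hydroxyoctadecan-1-one F4. Oxidation of the secondary alcohol with Dess–Martin periodinane (CH2Cl2, 25 °C) should then deliver 11.

3. Step 4. The Lewis acid may cleave the methyl ether next to the newly formed carbonyl, or acylation of the hindered ring may be sluggish. Fallback, setting out from 5 and returning at 8: phenol-directed Nencki-type C-acylation of the free resorcinol (AcOH, BF3·OEt2, 90 °C) should give 1-(2,4-dihydroxy-3,5-dimethylphenyl)ethan-1-one F5, acylated ortho to one hydroxyl and para to the other. Exhaustive O-methylation (Me2SO4, K2CO3, acetone, reflux) then gives 8, so that no Lewis acid ever meets the ortho ether.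

**Further compounds**
F1 | step 6 | 2-acetyl-3,5-dimethoxy-4,6-dimethylphenyl 2,2,2-trifluoroacetate | CC(=O)c1c(OC)c(C)c(OC)c(C)c1OC(=O)C(F)(F)F
F2 | step 6 | 1-(2-hydroxy-4,6-dimethoxy-3,5-dimethylphenyl)ethan-1-one | CC(=O)c1c(OC)c(C)c(OC)c(C)c1O
F3 | step 6 | 1-(2-hydroxy-4,6-dimethoxy-3,5-dimethylphenyl)octadecane-1,3-dione | CCCCCCCCCCCCCCCC(=O)CC(=O)c1c(OC)c(C)c(OC)c(C)c1O
F4 | step 5 | rac-1-(2,4-dimethoxy-3,5-dimethylphenyl)-3-hydroxyoctadecan-1-one | CCCCCCCCCCCCCCCC(O)CC(=O)c1cc(C)c(OC)c(C)c1OC
F5 | step 4 | 1-(2,4-dihydroxy-3,5-dimethylphenyl)ethan-1-one | CC(=O)c1cc(C)c(O)c(C)c1O
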